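**Retrosynthetic overview**
1. The target comes from the tetra-O-benzyl trans-dihydroflavonol by hydrogenolysis, and that from a C3 allyl ester by deallylative decarboxylation (C3 settles as the trans ketol).
2. Key disconnection C3–C4: an intramolecular crossed benzoin in which the ring A aldehyde carbon acts as an acyl anion (Breslow intermediate) toward a tethered α-keto ester, with dynamic kinetic resolution of the enolisable C2 centre.
3. The benzoin substrate comes from O-alkylation of a chelated ring A phenol with a β-chloro-α-keto ester (Darzens route from 4-(benzyloxy)benzaldehyde and allyl dichloroacetate).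
4. The ring A phenol comes from 2,4,6-trihydroxybenzaldehyde by Friedel–Crafts C-benzylation, then chelation-controlled bis-O-benzylation.
5. Ring order: ring A, ring B and the pendant benzyl ring are bought as arenes; ring C is the only ring formed (step 6).

In step 6, whichever antipode of the triazolium salt delivers the (2R) series is taken.

**Route**

Step 1
Reactants: 1 2,4,6-trihydroxybenzaldehyde; 2 4-(benzyloxy)benzyl alcohol
Product: 3 3-[4-(benzyloxy)benzyl]-2,4,6-trihydroxybenzaldehyde
Conditions: TsOH·H2O (5 mol%), MeCN, rt; 1 in threefold excess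
Reagents that add atoms: none
Why: Acid-catalysed Friedel–Crafts benzylation in which the para-benzyloxybenzyl cation is captured by the phloroglucinol ring of 1, whose two free positions are equivalent, so only one mono-C-benzyl isomer can form and the excess of 1 suppresses the bis-adduct; no stereocentre.

Step 2
Reactants: 3 3-[4-(benzyloxy)benzyl]-2,4,6-trihydroxybenzaldehyde
Product: 4 4,6-bis(benzyloxy)-3-[4-(benzyloxy)benzyl]-2-hydroxybenzaldehyde
Conditions: BnBr (2.1 equiv), K2CO3 (2.2 equiv), DMF, 0 °C to rt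
Reagents that add atoms: benzyl bromide, BrCc1ccccc1
Why: Williamson etherification under chelation control, in which the para hydroxyl reacts first, then the less hindered ortho hydroxyl, while the hydroxyl flanked by the formyl group and the benzyl substituent stays locked in a buttressed hydrogen bond to the aldehyde and is left free; no stereocentre.

Step 3
Reactants: 5 dichloroacetyl chloride; 6 allyl alcohol
Product: 7 allyl dichloroacetate
Conditions: pyridine, CH2Cl2, 0 °C to rt
Reagents that add atoms: none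
Why: Acylation of the alcohol by the acid chloride, with pyridine rather than a trialkylamine so that dichloroketene is not formed; no stereocentre.

Step 4
Reactants: 7 allyl dichloroacetate; 8 4-(benzyloxy)benzaldehyde
Product: 10 allyl 3-chloro-3-[4-(benzyloxy)phenyl]-2-oxopropanoate (racemic), via α-chloroglycidic ester 9 (not isolated)
Conditions: KOtBu, THF, −78 to 0 °C; then LiCl (10 mol%), rt
Reagents that add atoms: none
Why: Darzens condensation of the dichloroacetate enolate with the aldehyde gives the α-chloro epoxide, which chloride opens at the benzylic carbon with collapse to the β-chloro-α-keto ester (α-chloroglycidate rearrangement); the product is racemic and its stereocentre is deliberately labile.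

Step 5
Reactants: 4 4,6-bis(benzyloxy)-3-[4-(benzyloxy)benzyl]-2-hydroxybenzaldehyde; 10 allyl 3-chloro-3-[4-(benzyloxy)phenyl]-2-oxopropanoate
Product: 11 allyl 3-{3,5-bis(benzyloxy)-2-[4-(benzyloxy)benzyl]-6-formylphenoxy}-3-[4-(benzyloxy)phenyl]-2-oxopropanoate (racemic)
Conditions: Cs2CO3 (1.05 equiv), NaI (10 mol%), MeCN, 0 °C to rt
Reagents that add atoms: none
Why: Williamson-type SN2 displacement of a doubly activated (benzylic and α-keto) chloride by the caesium phenoxide, run cold to outrun Rap–Stoermer-type aldol closure onto the aldehyde; the new stereocentre is racemic and enolisable, which step 6 exploits.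

Step 6
Reactants: 11 allyl 3-{3,5-bis(benzyloxy)-2-[4-(benzyloxy)benzyl]-6-formylphenoxy}-3-[4-(benzyloxy)phenyl]-2-oxopropanoate
Product: 12 allyl (2R,3R)-5,7-bis(benzyloxy)-8-[4-(benzyloxy)benzyl]-2-[4-(benzyloxy)phenyl]-3-hydroxy-4-oxochromane-3-carboxylate
Conditions: cis-2-(pentafluorophenyl)-5a,10b-dihydro-4H,6H-indeno[2,1-b][1,2,4]triazolo[4,3-d][1,4]oxazin-2-ium tetrafluoroborate (15 mol%, used as the enantiomer that delivers (2R,3R)-12), iPr2NEt (30 mol%), 4 Å MS, toluene, rt
Reagents that add atoms: none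
Why: Proposed new method: the triazolylidene can form a Breslow intermediate (acyl anion equivalent) only at the aryl aldehyde, because the tethered carbonyl is a ketone that can neither become a donor nor expel the β-aryloxide, and this nucleophilic C4 adds to the activated keto carbon C3 through a hydrogen-bonded six-membered chair-like transition state with the C2 aryl group pseudo-equatorial while the amine interconverts the enantiomers of 11 through the enol, so one enantiomer is funnelled to the (2R) ring (dynamic kinetic resolution, the catalyst choosing the keto face and the chair relaying it to C2); the closest known reactions are the enantioselective intramolecular aldehyde–ketone crossed benzoin giving 3-hydroxychroman-4-ones and the dynamic kinetic crossed benzoin of aldehydes with racemising β-stereogenic α-keto esters.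

Step 7
Reactants: 12 allyl (2R,3R)-5,7-bis(benzyloxy)-8-[4-(benzyloxy)benzyl]-2-[4-(benzyloxy)phenyl]-3-hydroxy-4-oxochromane-3-carboxylate
Product: 15 (2R,3R)-5,7-bis(benzyloxy)-8-[4-(benzyloxy)benzyl]-2-[4-(benzyloxy)phenyl]-3-hydroxychroman-4-one, via β-keto acid 13 (not isolated), via enediol 14 (not isolated)
Conditions: Pd(PPh3)4 (5 mol%), HCO2H, Et3N, THF, rt; then DBU (20 mol%), 40 °C, argon
Reagents that add atoms: none
Why: Tsuji–Trost deallylation with formate as hydride source gives the β-keto acid, which decarboxylates to the enediol, and amine-catalysed ketonisation with C3 equilibration delivers the diequatorial 2,3-trans ketol (3-OH hydrogen-bonded to the C4 carbonyl), so C3 becomes (R) under thermodynamic control from the fixed, non-acidic (2R) centre.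

Step 8
Reactants: 15 (2R,3R)-5,7-bis(benzyloxy)-8-[4-(benzyloxy)benzyl]-2-[4-(benzyloxy)phenyl]-3-hydroxychroman-4-one
Product: 16 (2R,3R)-3,5,7-trihydroxy-8-(4-hydroxybenzyl)-2-(4-hydroxyphenyl)chroman-4-one
Conditions: H2 (1 atm), 10% Pd/C, EtOAc/MeOH, rt
Reagents that add atoms: none
Why: Hydrogenolysis of the four aryl benzyl ethers under neutral conditions, stopped after four equivalents of H2 so that the C4 ketone, the diarylmethane and the C2–O bond are untouched and neither stereocentre sees acid or base.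

**Compound list**
1 | 2,4,6-trihydroxybenzaldehyde | O=Cc1c(O)cc(O)cc1O | starting material
2 | 4-(benzyloxy)benzyl alcohol | OCc1ccc(OCc2ccccc2)cc1 | starting material
3 | 3-[4-(benzyloxy)benzyl]-2,4,6-trihydroxybenzaldehyde | O=Cc1c(O)cc(O)c(Cc2ccc(OCc3ccccc3)cc2)c1O | intermediate
4 | 4,6-bis(benzyloxy)-3-[4-(benzyloxy)benzyl]-2-hydroxybenzaldehyde | O=Cc1c(OCc2ccccc2)cc(OCc2ccccc2)c(Cc2ccc(OCc3ccccc3)cc2)c1O | intermediate
5 | dichloroacetyl chloride | O=C(Cl)C(Cl)Cl | starting material
6 | allyl alcohol | C=CCO | starting material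
7 | allyl dichloroacetate | C=CCOC(=O)C(Cl)Cl | intermediate
8 | 4-(benzyloxy)benzaldehyde | O=Cc1ccc(OCc2ccccc2)cc1 | starting material
9 | allyl 3-[4-(benzyloxy)phenyl]-2-chlorooxirane-2-carboxylate (racemic, not isolated) | C=CCOC(=O)C1(Cl)OC1c1ccc(OCc2ccccc2)cc1 | intermediate
10 | allyl 3-chloro-3-[4-(benzyloxy)phenyl]-2-oxopropanoate (racemic) | C=CCOC(=O)C(=O)C(Cl)c1ccc(OCc2ccccc2)cc1 | intermediate
11 | allyl 3-{3,5-bis(benzyloxy)-2-[4-(benzyloxy)benzyl]-6-formylphenoxy}-3-[4-(benzyloxy)phenyl]-2-oxopropanoate (racemic) | C=CCOC(=O)C(=O)C(Oc1c(C=O)c(OCc2ccccc2)cc(OCc2ccccc2)c1Cc1ccc(OCc2ccccc2)cc1)c1ccc(OCc2ccccc2)cc1 | intermediate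
12 | allyl (2R,3R)-5,7-bis(benzyloxy)-8-[4-(benzyloxy)benzyl]-2-[4-(benzyloxy)phenyl]-3-hydroxy-4-oxochromane-3-carboxylate (3-OH trans to the C2 aryl group) | O=C1c2c(OCc3ccccc3)cc(OCc3ccccc3)c(Cc3ccc(OCc4ccccc4)cc3)c2O[C@H](c2ccc(OCc3ccccc3)cc2)[C@]1(O)C(=O)OCC=C | intermediate
13 | (2R,3R)-5,7-bis(benzyloxy)-8-[4-(benzyloxy)benzyl]-2-[4-(benzyloxy)phenyl]-3-hydroxy-4-oxochromane-3-carboxylic acid (not isolated) | O=C1c2c(OCc3ccccc3)cc(OCc3ccccc3)c(Cc3ccc(OCc4ccccc4)cc3)c2O[C@H](c2ccc(OCc3ccccc3)cc2)[C@]1(O)C(=O)O | intermediate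
14 | (2R)-5,7-bis(benzyloxy)-8-[4-(benzyloxy)benzyl]-2-[4-(benzyloxy)phenyl]-2H-chromene-3,4-diol (not isolated) | OC1=C(O)[C@@H](c2ccc(OCc3ccccc3)cc2)Oc2c1c(OCc1ccccc1)cc(OCc1ccccc1)c2Cc1ccc(OCc2ccccc2)cc1 | intermediate
15 | (2R,3R)-5,7-bis(benzyloxy)-8-[4-(benzyloxy)benzyl]-2-[4-(benzyloxy)phenyl]-3-hydroxychroman-4-one | O=C1c2c(OCc3ccccc3)cc(OCc3ccccc3)c(Cc3ccc(OCc4ccccc4)cc3)c2O[C@H](c2ccc(OCc3ccccc3)cc2)[C@H]1O | intermediate
16 | (2R,3R)-3,5,7-trihydroxy-8-(4-hydroxybenzyl)-2-(4-hydroxyphenyl)chroman-4-one | O=C1c2c(O)cc(O)c(Cc3ccc(O)cc3)c2O[C@H](c2ccc(O)cc2)[C@H]1O | target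

**Step count and risks**
Total steps: 8. Longest linear sequence: 6 (steps 1, 2, 5, 6, 7, 8).

Step 6 is the most likely to fail.
- The 2,6-dioxygenated, electron-rich aldehyde may be too hindered to give the Breslow intermediate.
- Aldol closure of the enol carbon onto the aldehyde (toward a benzofuran) may compete.
- Cyclisation through the other chair would give a diastereomer of opposite C2 configuration and erode the ee; recrystallising 12 would be the remedy.

Fallback: drop the benzoin and set C2 by asymmetric conjugate arylation, setting out from 4 and coming back at 15. MeMgBr adds to 4 to give the carbinol 1-{4,6-bis(benzyloxy)-3-[4-(benzyloxy)benzyl]-2-hydroxyphenyl}ethan-1-ol F1. MnO2 oxidises it to the acetophenone 1-{4,6-bis(benzyloxy)-3-[4-(benzyloxy)benzyl]-2-hydroxyphenyl}ethan-1-one F2. Me2NCH(OMe)2 converts this into the enaminone (E)-1-{4,6-bis(benzyloxy)-3-[4-(benzyloxy)benzyl]-2-hydroxyphenyl}-3-(dimethylamino)prop-2-en-1-one F3, which HCl closes to the chromone 5,7-bis(benzyloxy)-8-[4-(benzyloxy)benzyl]-4H-chromen-4-one F4. Pd(OCOCF3)2 with the chiral ligand 4-tert-butyl-2-(pyridin-2-yl)-4,5-dihydrooxazole (the enantiomer that gives 2S) adds 4-(benzyloxy)phenylboronic acid to give the flavanone (2S)-5,7-bis(benzyloxy)-8-[4-(benzyloxy)benzyl]-2-[4-(benzyloxy)phenyl]chroman-4-one F5. Its lithium enolate (LiHMDS, THF, −78 °C) is hydroxylated anti to the aryl group by 2-(phenylsulfonyl)-3-phenyloxaziridine to give 15.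

Step 5 is the second risk: the phenol of 4 is hindered and chelated, and both 10 and 11 are base-labile. Fallback: replace the SN2 step by a neutral carbenoid O–H insertion, setting out from 10 and 4 and coming back at 11. Zn in AcOH removes the chlorine of 10 to give the pyruvate allyl 3-[4-(benzyloxy)phenyl]-2-oxopropanoate F6. Diazo transfer (4-acetamidobenzenesulfonyl azide, DBU, MeCN) gives allyl 3-[4-(benzyloxy)phenyl]-3-diazo-2-oxopropanoate F7. Rh2(OAc)4 (1 mol%, CH2Cl2, rt) then inserts its carbenoid into the O–H bond of 4 to give 11.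

Step 7 is the third risk: kinetic protonation of the enediol anti to the aryl group may give the 2,3-cis ketol, and forcing equilibration with base may open ring C by E1cB and racemise C2. Fallback: invert C3 by substitution instead of equilibration, setting out from 12 and coming back at 15. Run the deallylation and decarboxylation without DBU and isolate the cis ketol (2R,3S)-5,7-bis(benzyloxy)-8-[4-(benzyloxy)benzyl]-2-[4-(benzyloxy)phenyl]-3-hydroxychroman-4-one F8. A Mitsunobu reaction (4-nitrobenzoic acid, PPh3, diisopropyl azodicarboxylate, THF) inverts C3 to give (2R,3R)-5,7-bis(benzyloxy)-8-[4-(benzyloxy)benzyl]-2-[4-(benzyloxy)phenyl]-4-oxochroman-3-yl 4-nitrobenzoate F9. Methanolysis (K2CO3, MeOH, 0 °C) then gives 15.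

**Further compounds**
F1 | step 6 | 1-{4,6-bis(benzyloxy)-3-[4-(benzyloxy)benzyl]-2-hydroxyphenyl}ethan-1-ol (racemic) | CC(O)c1c(OCc2ccccc2)cc(OCc2ccccc2)c(Cc2ccc(OCc3ccccc3)cc2)c1O
F2 | step 6 | 1-{4,6-bis(benzyloxy)-3-[4-(benzyloxy)benzyl]-2-hydroxyphenyl}ethan-1-one | CC(=O)c1c(OCc2ccccc2)cc(OCc2ccccc2)c(Cc2ccc(OCc3ccccc3)cc2)c1O
F3 | step 6 | (E)-1-{4,6-bis(benzyloxy)-3-[4-(benzyloxy)benzyl]-2-hydroxyphenyl}-3-(dimethylamino)prop-2-en-1-one | CN(C)/C=C/C(=O)c1c(OCc2ccccc2)cc(OCc2ccccc2)c(Cc2ccc(OCc3ccccc3)cc2)c1O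
F4 | step 6 | 5,7-bis(benzyloxy)-8-[4-(benzyloxy)benzyl]-4H-chromen-4-one | O=c1ccoc2c(Cc3ccc(OCc4ccccc4)cc3)c(OCc3ccccc3)cc(OCc3ccccc3)c12
F5 | step 6 | (2S)-5,7-bis(benzyloxy)-8-[4-(benzyloxy)benzyl]-2-[4-(benzyloxy)phenyl]chroman-4-one | O=C1c2c(OCc3ccccc3)cc(OCc3ccccc3)c(Cc3ccc(OCc4ccccc4)cc3)c2O[C@H](c2ccc(OCc3ccccc3)cc2)C1
F6 | step 5 | allyl 3-[4-(benzyloxy)phenyl]-2-oxopropanoate | C=CCOC(=O)C(=O)Cc1ccc(OCc2ccccc2)cc1
F7 | step 5 | allyl 3-[4-(benzyloxy)phenyl]-3-diazo-2-oxopropanoate | C=CCOC(=O)C(=O)C(=[N+]=[N-])c1ccc(OCc2ccccc2)cc1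
F8 | step 7 | (2R,3S)-5,7-bis(benzyloxy)-8-[4-(benzyloxy)benzyl]-2-[4-(benzyloxy)phenyl]-3-hydroxychroman-4-one | O=C1c2c(OCc3ccccc3)cc(OCc3ccccc3)c(Cc3ccc(OCc4ccccc4)cc3)c2O[C@H](c2ccc(OCc3ccccc3)cc2)[C@@H]1O
F9 | step 7 | (2R,3R)-5,7-bis(benzyloxy)-8-[4-(benzyloxy)benzyl]-2-[4-(benzyloxy)phenyl]-4-oxochroman-3-yl 4-nitrobenzoate | O=C1c2c(OCc3ccccc3)cc(OCc3ccccc3)c(Cc3ccc(OCc4ccccc4)cc3)c2O[C@H](c2ccc(OCc3ccccc3)cc2)[C@H]1OC(=O)c1ccc(cc1)[N+](=O)[O-]
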